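Each naphthalene unit is numbered as an 8-methoxynaphthalen-1-ol: terminal unit A is bonded through carbon 2 to carbon 4 of central unit B, whose carbon 2 carries carbon 4 of terminal unit C. The disconnection lies inside the oxygenated ring of unit C: carbon 4, para to the hydroxyl-bearing carbon 1, and its neighbour carbon 3 are traced back to a diaryl ketone carbon and the terminal carbon of an aryl vinyl ketone, held ortho on one methoxybenzene. One SmI2 ketyl–enone cyclisation joins these carbons and closes that ring as a 4-aryl-4-hydroxy-1-tetralone, which acid dehydrates, aromatises and deprotects. The precursor is a 1-(2-aroyl-6-methoxyphenyl)prop-2-en-1-one whose aroyl group is the bis-MOM binaphthyl of units A and B.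

Key step: step 11

Remark: the target structure specifies no stereogenic element, and neither biaryl axis (one ortho oxygen substituent beside hydrogen atoms) should be configurationally stable, so no axial control is planned and 17 is carried as a racemate.

Step 1
Reactants: 1 naphthalene-1,8-diol
Product: 2 8-methoxynaphthalen-1-ol
Conditions: MeI (1.05 equiv), K2CO3, acetone, rt to 50 °C, Ar
Reagents that add atoms: iodomethane, CI
Why: Williamson O-methylation should stop at the monoether because the peri hydrogen bond makes the first hydroxyl far more acidic than the second.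

Step 2
Reactants: 2 8-methoxynaphthalen-1-ol
Product: 3 8-methoxy-1-(methoxymethoxy)naphthalene
Conditions: NaH, MOMCl, DMF, 0 °C to rt
Reagents that add atoms: chloromethyl methyl ether, COCCl
Why: O-alkylation of the sodium naphthoxide (acetal protection) installs a MOM group that later directs metalation and falls in the final acid step.

Step 3
Reactants: 3 8-methoxy-1-(methoxymethoxy)naphthalene
Product: 5 2-[8-methoxy-1-(methoxymethoxy)naphthalen-2-yl]-4,4,5,5-tetramethyl-1,3,2-dioxaborolane, via 2-lithiated naphthyl MOM ether 4 (not isolated)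
Conditions: n-BuLi, TMEDA, Et2O, 0 °C to rt; iPrOBpin, −78 °C to rt; H2O
Reagents that add atoms: 2-isopropoxy-4,4,5,5-tetramethyl-1,3,2-dioxaborolane, CC(C)OB1OC(C)(C)C(C)(C)O1
Why: Directed ortho-metalation followed by borate trapping should place boron at position 2, since the MOM ether is a stronger director than the methoxy group.

Step 4
Reactants: 2 8-methoxynaphthalen-1-ol
Product: 6 4-bromo-8-methoxynaphthalen-1-ol
Conditions: NBS (1.0 equiv), MeCN, −20 to 0 °C, dark
Reagents that add atoms: N-bromosuccinimide, O=C1CCC(=O)N1Br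
Why: Electrophilic aromatic bromination should go para to the free hydroxyl (position 4, an alpha position), because the hydrogen-bonded hydroxyl out-directs the methoxy group and acetonitrile favours para over ortho attack.

Step 5
Reactants: 6 4-bromo-8-methoxynaphthalen-1-ol
Product: 7 4-bromo-8-methoxy-1-(methoxymethoxy)naphthalene
Conditions: NaH, MOMCl, DMF, 0 °C to rt
Reagents that add atoms: chloromethyl methyl ether, COCCl
Why: The same naphthoxide O-alkylation (MOM protection) as in step 2 masks the phenol before cross-coupling and metalation.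

Step 6
Reactants: 5 2-[8-methoxy-1-(methoxymethoxy)naphthalen-2-yl]-4,4,5,5-tetramethyl-1,3,2-dioxaborolane; 7 4-bromo-8-methoxy-1-(methoxymethoxy)naphthalene
Product: 8 8-methoxy-2-[5-methoxy-4-(methoxymethoxy)naphthalen-1-yl]-1-(methoxymethoxy)naphthalene (bis-MOM A–B binaphthyl)
Conditions: Pd(dppf)Cl2 (5 mol%), K3PO4, 1,4-dioxane/H2O, 90 °C
Reagents that add atoms: none
Why: Suzuki–Miyaura cross-coupling joins position 2 of unit A to position 4 of unit B with defined regiochemistry, and one ortho alkoxy group plus one peri hydrogen is a modest steric demand for this catalyst.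

Step 7
Reactants: 8 8-methoxy-2-[5-methoxy-4-(methoxymethoxy)naphthalen-1-yl]-1-(methoxymethoxy)naphthalene
Product: 10 8-methoxy-4-[8-methoxy-1-(methoxymethoxy)naphthalen-2-yl]-1-(methoxymethoxy)naphthalene-2-carbaldehyde, via lithiated binaphthyl 9 (not isolated)
Conditions: n-BuLi, TMEDA, THF, −20 to 0 °C; DMF, −78 °C to rt; H2O
Reagents that add atoms: N,N-dimethylformamide, CN(C)C=O
Why: Directed ortho-metalation and formylation should occur at position 2 of unit B, the only free position ortho to a MOM ether now that the matching position of unit A is arylated.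

Step 8
Reactants: 11 2-bromo-6-methoxybenzaldehyde; 12 vinylmagnesium bromide
Product: 13 1-(2-bromo-6-methoxyphenyl)prop-2-en-1-ol (racemic)
Conditions: THF, −78 to 0 °C; H2O
Reagents that add atoms: none
Why: Grignard 1,2-addition to the aldehyde leaves the aryl bromide untouched at low temperature; the new carbinol centre is uncontrolled and is erased in step 10.

Step 9
Reactants: 13 1-(2-bromo-6-methoxyphenyl)prop-2-en-1-ol; 10 8-methoxy-4-[8-methoxy-1-(methoxymethoxy)naphthalen-2-yl]-1-(methoxymethoxy)naphthalene-2-carbaldehyde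
Product: 15 1-[2-(hydroxy{8-methoxy-4-[8-methoxy-1-(methoxymethoxy)naphthalen-2-yl]-1-(methoxymethoxy)naphthalen-2-yl}methyl)-6-methoxyphenyl]prop-2-en-1-ol (diastereomer mixture), via dilithio alkoxide 14 (not isolated)
Conditions: 13, n-BuLi (2.1 equiv), THF, −78 °C; then 10, −78 to −20 °C; H2O
Reagents that add atoms: none
Why: Deprotonation then bromine–lithium exchange gives an alkoxide-bearing aryllithium that needs no protecting group, and its 1,2-addition to the aldehyde makes the future bond between unit B and unit C; both carbinol centres form without control and are erased in step 10.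

Step 10
Reactants: 15 1-[2-(hydroxy{8-methoxy-4-[8-methoxy-1-(methoxymethoxy)naphthalen-2-yl]-1-(methoxymethoxy)naphthalen-2-yl}methyl)-6-methoxyphenyl]prop-2-en-1-ol
Product: 16 1-[2-({8-methoxy-4-[8-methoxy-1-(methoxymethoxy)naphthalen-2-yl]-1-(methoxymethoxy)naphthalen-2-yl}carbonyl)-6-methoxyphenyl]prop-2-en-1-one
Conditions: Dess–Martin periodinane (3 equiv), NaHCO3, CH2Cl2, 0 °C to rt; used at once
Reagents that add atoms: none
Why: Dess–Martin oxidation should convert both secondary benzylic alcohols to ketones without touching the MOM acetals or the vinyl group, the bicarbonate buffer suppressing acid-promoted cyclodehydration of the half-oxidised hydroxy ketone.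

Step 11
Reactants: 16 1-[2-({8-methoxy-4-[8-methoxy-1-(methoxymethoxy)naphthalen-2-yl]-1-(methoxymethoxy)naphthalen-2-yl}carbonyl)-6-methoxyphenyl]prop-2-en-1-one
Product: 17 4-hydroxy-8-methoxy-4-{8-methoxy-4-[8-methoxy-1-(methoxymethoxy)naphthalen-2-yl]-1-(methoxymethoxy)naphthalen-2-yl}-3,4-dihydronaphthalen-1(2H)-one (racemic)
Conditions: SmI2 (0.1 M in THF, 2.5 equiv), t-BuOH (3 equiv), THF, −78 to 0 °C, 16 added slowly to ≤0.005 M; H2O
Reagents that add atoms: none
Why: SmI2 (divalent samarium) transfers one electron to the diaryl ketone, and the resulting ketyl carbon radical adds to the terminal carbon of the neighbouring aryl vinyl ketone; a second electron converts the alpha-keto radical into a samarium enolate that tert-butanol protonates. The closest known reaction type is the SmI2 ketyl–olefin reductive cyclisation onto an alpha,beta-unsaturated carbonyl acceptor. The single ring formed, the oxygenated ring of unit C, closes in the 6-endo-trig mode through the new bond between carbons 3 and 4 of that unit, whereas 5-exo attack at the alpha carbon would pair a nucleophilic radical with the electron-rich end of the enone and leave an unstabilised primary radical. The one new stereocentre, the carbinol carbon 4 of unit C, has no controlling element and forms as a racemate, which does not matter because it is destroyed on aromatisation. The step needs ring closure to be faster than pinacol coupling, enone dimerisation and plain ketone reduction; the ortho placement of both carbonyl arms on one benzene ring, together with slow addition at high dilution, should secure this. Should the enone accept the first electron instead, its terminal carbon would attack the ketone and form the same bond.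

Step 12
Reactants: 17 4-hydroxy-8-methoxy-4-{8-methoxy-4-[8-methoxy-1-(methoxymethoxy)naphthalen-2-yl]-1-(methoxymethoxy)naphthalen-2-yl}-3,4-dihydronaphthalen-1(2H)-one
Product: 20 2-(4-hydroxy-5-methoxynaphthalen-1-yl)-4-(1-hydroxy-8-methoxynaphthalen-2-yl)-8-methoxynaphthalen-1-ol, via dienone keto tautomer 18 (not isolated), via bis-MOM ternaphthol 19 (not isolated)
Conditions: HCl (3 M in MeOH), THF, degassed, 50 °C
Reagents that add atoms: none
Why: Acid-catalysed E1 dehydration of the doubly benzylic tertiary alcohol gives the 3,4-ene, whose keto form tautomerises to the naphthol (aromatisation), and methanolic HCl then cleaves both aryl MOM acetals by transacetalisation, the carbinol stereocentre being removed on the way.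

Compound list
1 | naphthalene-1,8-diol | Oc1cccc2cccc(O)c12 | starting material
2 | 8-methoxynaphthalen-1-ol | COc1cccc2cccc(O)c12 | intermediate
3 | 8-methoxy-1-(methoxymethoxy)naphthalene | COCOc1cccc2cccc(OC)c12 | intermediate
4 | [8-methoxy-1-(methoxymethoxy)naphthalen-2-yl]lithium (not isolated) | [Li]c1ccc2cccc(OC)c2c1OCOC | intermediate
5 | 2-[8-methoxy-1-(methoxymethoxy)naphthalen-2-yl]-4,4,5,5-tetramethyl-1,3,2-dioxaborolane | CC1(C)OB(OC1(C)C)c1ccc2cccc(OC)c2c1OCOC | intermediate
6 | 4-bromo-8-methoxynaphthalen-1-ol | COc1cccc2c(Br)ccc(O)c12 | intermediate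
7 | 4-bromo-8-methoxy-1-(methoxymethoxy)naphthalene | COCOc1ccc(Br)c2cccc(OC)c12 | intermediate
8 | 8-methoxy-2-[5-methoxy-4-(methoxymethoxy)naphthalen-1-yl]-1-(methoxymethoxy)naphthalene (bis-MOM A–B binaphthyl) | COCOc1c(-c2ccc(OCOC)c3c(OC)cccc23)ccc2cccc(OC)c12 | intermediate
9 | {8-methoxy-4-[8-methoxy-1-(methoxymethoxy)naphthalen-2-yl]-1-(methoxymethoxy)naphthalen-2-yl}lithium (not isolated) | [Li]c1cc(-c2ccc3cccc(OC)c3c2OCOC)c2cccc(OC)c2c1OCOC | intermediate
10 | 8-methoxy-4-[8-methoxy-1-(methoxymethoxy)naphthalen-2-yl]-1-(methoxymethoxy)naphthalene-2-carbaldehyde | O=Cc1cc(-c2ccc3cccc(OC)c3c2OCOC)c2cccc(OC)c2c1OCOC | intermediate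
11 | 2-bromo-6-methoxybenzaldehyde | COc1cccc(Br)c1C=O | starting material
12 | vinylmagnesium bromide | C=C[Mg]Br | starting material
13 | 1-(2-bromo-6-methoxyphenyl)prop-2-en-1-ol, racemic | C=CC(O)c1c(OC)cccc1Br | intermediate
14 | lithium 1-(2-lithio-6-methoxyphenyl)prop-2-en-1-olate (not isolated) | [Li]OC(C=C)c1c(OC)cccc1[Li] | intermediate
15 | 1-[2-(hydroxy{8-methoxy-4-[8-methoxy-1-(methoxymethoxy)naphthalen-2-yl]-1-(methoxymethoxy)naphthalen-2-yl}methyl)-6-methoxyphenyl]prop-2-en-1-ol, diastereomer mixture | C=CC(O)c1c(OC)cccc1C(O)c1cc(-c2ccc3cccc(OC)c3c2OCOC)c2cccc(OC)c2c1OCOC | intermediate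
16 | 1-[2-({8-methoxy-4-[8-methoxy-1-(methoxymethoxy)naphthalen-2-yl]-1-(methoxymethoxy)naphthalen-2-yl}carbonyl)-6-methoxyphenyl]prop-2-en-1-one | C=CC(=O)c1c(OC)cccc1C(=O)c1cc(-c2ccc3cccc(OC)c3c2OCOC)c2cccc(OC)c2c1OCOC | intermediate
17 | 4-hydroxy-8-methoxy-4-{8-methoxy-4-[8-methoxy-1-(methoxymethoxy)naphthalen-2-yl]-1-(methoxymethoxy)naphthalen-2-yl}-3,4-dihydronaphthalen-1(2H)-one, racemic, one enantiomer drawn | O=C1CC[C@@](O)(c2cc(-c3ccc4cccc(OC)c4c3OCOC)c3cccc(OC)c3c2OCOC)c2cccc(OC)c12 | intermediate
18 | 8-methoxy-4-{8-methoxy-4-[8-methoxy-1-(methoxymethoxy)naphthalen-2-yl]-1-(methoxymethoxy)naphthalen-2-yl}naphthalen-1(2H)-one (not isolated) | O=C1CC=C(c2cc(-c3ccc4cccc(OC)c4c3OCOC)c3cccc(OC)c3c2OCOC)c2cccc(OC)c12 | intermediate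
19 | 8-methoxy-4-{8-methoxy-4-[8-methoxy-1-(methoxymethoxy)naphthalen-2-yl]-1-(methoxymethoxy)naphthalen-2-yl}naphthalen-1-ol (not isolated) | COCOc1c(-c2ccc(O)c3c(OC)cccc23)cc(-c2ccc3cccc(OC)c3c2OCOC)c2cccc(OC)c12 | intermediate
20 | 2-(4-hydroxy-5-methoxynaphthalen-1-yl)-4-(1-hydroxy-8-methoxynaphthalen-2-yl)-8-methoxynaphthalen-1-ol | COc1cccc2ccc(-c3cc(-c4ccc(O)c5c(OC)cccc45)c(O)c4c(OC)cccc34)c(O)c12 | target

Total step count: 12 steps.
Longest linear sequence: 9 steps (steps 1, 2, 3, 6, 7, 9, 10, 11, 12).

Steps most likely to fail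

Step 11. Intermolecular ketyl coupling, or reductive dimerisation or polymerisation of the vinyl ketone, may outpace ring closure. Two-electron reduction of the diaryl ketone followed by cyclodehydration may also intervene. The fallback replaces ring construction by a second cross-coupling; it sets out from binaphthyl 8 and bromide 7 and rejoins the route at target 20. Compound 8 is lithiated as in step 7 to give 9, which is trapped with iPrOBpin to give the pinacol boronate F1, with boron at position 2 of unit B. Suzuki–Miyaura coupling of F1 with 7 (Pd(OAc)2, SPhos, K3PO4, toluene/H2O, 100 °C) should form the bond between unit B and unit C directly and give the tris-MOM ternaphthyl F2. HCl in MeOH/THF at 50 °C then removes the three MOM groups to give 20.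

Step 9. Bromine–lithium exchange beside a free alkoxide may be incomplete, butyllithium may carbometalate the allylic alkoxide, or the dilithio species may precipitate and starve the addition. The fallback builds the same diol by directed metalation of a benzamide; it sets out from aldehyde 10 and rejoins at diol 15. Commercial N,N-diethyl-2-methoxybenzamide is lithiated ortho to the amide (s-BuLi, TMEDA, THF, −78 °C) to give the ortho-lithiated amide F3, which adds to 10 to give hydroxy amide F4. Warming the lithium alkoxide, or if needed catalytic PPTS in toluene at 80 °C, should lactonise it to the 3-aryl-7-methoxyphthalide F5. Diisobutylaluminium hydride (i-Bu2AlH, CH2Cl2, −78 °C) gives lactol F6, and excess vinylmagnesium bromide 12 (THF, 0 °C) opens it to 15.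

Step 4. Bromination may lose regiocontrol through ortho attack at position 2, attack on the methoxy-bearing ring or double bromination. The fallback makes the bond between units A and B by carbonyl addition instead of cross-coupling; it sets out from 3 and rejoins at binaphthyl 8, bypassing 5, 6 and 7. Commercial juglone (5-hydroxynaphthalene-1,4-dione) is O-methylated (MeI, Ag2O, CH2Cl2) to 5-methoxynaphthalene-1,4-dione F7. Aryllithium 4, made from 3 as in step 3, is added at −78 °C and should attack the quinone carbonyl remote from the methoxy group, the one not deactivated by a peri methoxy donor, to give quinol F8. Zinc dust in AcOH/THF removes the tertiary hydroxyl reductively and aromatises to naphthol F9, whose hydroxyl ends up peri to the methoxy group and para to unit A. NaH/MOMCl in DMF then gives 8.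

Further compounds
F1 | step 11 | 2-{8-methoxy-4-[8-methoxy-1-(methoxymethoxy)naphthalen-2-yl]-1-(methoxymethoxy)naphthalen-2-yl}-4,4,5,5-tetramethyl-1,3,2-dioxaborolane | CC1(C)OB(OC1(C)C)c1cc(-c2ccc3cccc(OC)c3c2OCOC)c2cccc(OC)c2c1OCOC
F2 | step 11 | tris-MOM ternaphthyl, 8-methoxy-2-[5-methoxy-4-(methoxymethoxy)naphthalen-1-yl]-4-[8-methoxy-1-(methoxymethoxy)naphthalen-2-yl]-1-(methoxymethoxy)naphthalene | COCOc1ccc(-c2cc(-c3ccc4cccc(OC)c4c3OCOC)c3cccc(OC)c3c2OCOC)c2cccc(OC)c12
F3 | step 9 | [2-(diethylcarbamoyl)-3-methoxyphenyl]lithium | CCN(CC)C(=O)c1c([Li])cccc1OC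
F4 | step 9 | N,N-diethyl-2-(hydroxy{8-methoxy-4-[8-methoxy-1-(methoxymethoxy)naphthalen-2-yl]-1-(methoxymethoxy)naphthalen-2-yl}methyl)-6-methoxybenzamide, racemic | CCN(CC)C(=O)c1c(OC)cccc1C(O)c1cc(-c2ccc3cccc(OC)c3c2OCOC)c2cccc(OC)c2c1OCOC
F5 | step 9 | 7-methoxy-3-{8-methoxy-4-[8-methoxy-1-(methoxymethoxy)naphthalen-2-yl]-1-(methoxymethoxy)naphthalen-2-yl}isobenzofuran-1(3H)-one, racemic | O=C1OC(c2cc(-c3ccc4cccc(OC)c4c3OCOC)c3cccc(OC)c3c2OCOC)c2cccc(OC)c12
F6 | step 9 | 7-methoxy-3-{8-methoxy-4-[8-methoxy-1-(methoxymethoxy)naphthalen-2-yl]-1-(methoxymethoxy)naphthalen-2-yl}-1,3-dihydroisobenzofuran-1-ol, diastereomer mixture | OC1OC(c2cc(-c3ccc4cccc(OC)c4c3OCOC)c3cccc(OC)c3c2OCOC)c2cccc(OC)c12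
F7 | step 4 | 5-methoxynaphthalene-1,4-dione | COc1cccc2C(=O)C=CC(=O)c12
F8 | step 4 | 4-hydroxy-8-methoxy-4-[8-methoxy-1-(methoxymethoxy)naphthalen-2-yl]naphthalen-1(4H)-one, racemic | O=C1C=CC(O)(c2ccc3cccc(OC)c3c2OCOC)c2cccc(OC)c12
F9 | step 4 | 8-methoxy-4-[8-methoxy-1-(methoxymethoxy)naphthalen-2-yl]naphthalen-1-ol | Oc1ccc(-c2ccc3cccc(OC)c3c2OCOC)c2cccc(OC)c12
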